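**Plan**

- Retrosynthesis first removes the N-SEM, N-tosyl and C2-SiEt3 groups, then cuts N1–C2 and C3–C3a of the 6-bromoindole, then the imidazole C4–indole C3 bond and the imidazole C2–alkyne bond, back to 4-bromoimidazole.
- Enabling feature: the 6-bromoindole is attached through its C3 to imidazole C2, so its C2–C3 pair can be carried as an alkyne on imidazole C2. Its benzo ring plus N1 is 5-bromo-2-iodoaniline, whose bromine para to the C–I carbon becomes C6–Br.
- Forward order: the imidazole is bought and dressed (SEM, C2 iodide, silylalkyne); the unsubstituted indole is bought as its C3 boronic acid and joined at C4; the pyrrole ring of the bromoindole is the only ring made and is closed last; two deprotections finish.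
- Stereochemistry: none. The target is an achiral, fully aromatic tris-heterocycle; no stereocentre is made or needed.

Key step: step 5

Remark: the target has no stereogenic element, so the demand for a single enantiomer is met trivially. Compounds 1, 6, 8 and 10 are taken as catalogue chemicals. SEM = [2-(trimethylsilyl)ethoxy]methyl; Ts = 4-methylbenzenesulfonyl.

**Route**

Step 1
Reactants: 1 4-bromo-1H-imidazole
Product: 3 4-bromo-1-{[2-(trimethylsilyl)ethoxy]methyl}-1H-imidazole, via sodium 4-bromoimidazolide 2 (not isolated)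
Conditions: NaH, THF, 0 °C; then SEMCl, 0 °C → rt
Reagents that add atoms: 2-(trimethylsilyl)ethoxymethyl chloride (SEMCl), C[Si](C)(C)CCOCCl
Why: N-alkylation of the imidazolide (SEM protection) should favour the nitrogen remote from bromine on steric and electronic grounds, giving mainly the 1,4-isomer, with the minor 1,5-isomer removed by chromatography.

Step 2
Reactants: 3 4-bromo-1-SEM-imidazole
Product: 5 4-bromo-2-iodo-1-{[2-(trimethylsilyl)ethoxy]methyl}-1H-imidazole, via 2-lithio-4-bromo-1-SEM-imidazole 4 (not isolated)
Conditions: LDA, THF, −78 °C; then I2, −78 °C → rt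
Reagents that add atoms: iodine, II
Why: Directed deprotonation at C2, the most acidic C–H between the two nitrogens and assisted by the SEM oxygen, by an amide base that does not exchange the C4 bromine, followed by iodination of the aryllithium.

Step 3
Reactants: 5 4-bromo-2-iodo-1-SEM-imidazole; 6 triethylsilylacetylene
Product: 7 4-bromo-1-SEM-2-[(triethylsilyl)ethynyl]-1H-imidazole
Conditions: PdCl2(PPh3)2 (cat.), CuI (cat.), Et3N, THF, rt
Reagents that add atoms: none
Why: Sonogashira coupling in which oxidative addition at the C2–I bond is far faster than at C4–Br, so only the iodide should be alkynylated at room temperature.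

Step 4
Reactants: 7 4-bromo-1-SEM-2-[(triethylsilyl)ethynyl]imidazole; 8 (1-tosyl-1H-indol-3-yl)boronic acid
Product: 9 1-SEM-4-(1-tosyl-1H-indol-3-yl)-2-[(triethylsilyl)ethynyl]-1H-imidazole
Conditions: Pd(dppf)Cl2 (cat.), K3PO4, 1,4-dioxane/H2O, 85 °C
Reagents that add atoms: none
Why: Suzuki–Miyaura coupling at the remaining C4–Br with an N-sulfonyl indol-3-ylboronic acid, under alcohol-free phosphate conditions mild enough to keep the alkynyl–SiEt3 bond and the N-tosyl group.

Step 5
Reactants: 9 1-SEM-4-(1-tosylindol-3-yl)-2-[(triethylsilyl)ethynyl]imidazole; 10 5-bromo-2-iodoaniline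
Product: 11 6-bromo-3-[1-SEM-4-(1-tosyl-1H-indol-3-yl)-1H-imidazol-2-yl]-2-(triethylsilyl)-1H-indole
Conditions: Pd(OAc)2 (cat.), LiCl, K2CO3, DMF, 100 °C
Reagents that add atoms: none
Why: Larock heteroannulation: Pd(0) inserts into the C–I bond of 10, the arylpalladium adds syn across the alkyne of 9 with the aryl carbon going to the imidazole-bearing carbon (C3–C3a) and palladium to the silyl-bearing carbon, the aniline nitrogen displaces halide on palladium to give a six-membered azapalladacycle, and C–N reductive elimination forms N1–C2. The closest known reaction type is the annulation of free 2-iodoanilines with aryl(trialkylsilyl)acetylenes, which gives 3-aryl-2-silylindoles. The one ring closed is the pyrrole ring of the bromoindole, closed by reductive elimination from the palladacycle in a formal [3+2] union of the C–C–N unit of the aniline with the two alkyne carbons. No stereocentre is formed. Two selectivities are needed: insertion at C–I and not at C–Br, secured by the much more reactive C–I bond under phosphine-free palladium, and aryl delivery to the imidazole-bearing carbon, secured by the bulk of SiEt3, which has to sit next to palladium and so ends at indole C2. Because the bromine of 10 is para to the iodine-bearing carbon, it can only become C6–Br.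

Step 6
Reactants: 11 6-bromo-3-[1-SEM-4-(1-tosylindol-3-yl)imidazol-2-yl]-2-(triethylsilyl)-1H-indole
Product: 12 6-bromo-3-[4-(1H-indol-3-yl)-1-SEM-1H-imidazol-2-yl]-2-(triethylsilyl)-1H-indole
Conditions: KOH, EtOH/THF/H2O, 60 °C
Reagents that add atoms: none
Why: Standard N-detosylation of an indole by hydroxide attack at sulfur with the indolide as leaving group; the SEM aminal ether, the aryl bromide and the hindered C2–SiEt3 bond on the electron-rich indolide should not be attacked.

Step 7
Reactants: 12 6-bromo-3-[4-(1H-indol-3-yl)-1-SEM-imidazol-2-yl]-2-(triethylsilyl)-1H-indole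
Product: 13 nortopsentin B, 6-bromo-3-[4-(1H-indol-3-yl)-1H-imidazol-2-yl]-1H-indole
Conditions: TBAF, THF, 65 °C
Reagents that add atoms: none
Why: Fluoride attacks both silicon atoms, so fluoride-induced fragmentation of the SEM group (Me3SiF, ethene, formaldehyde) frees the imidazole N–H and fluoride-induced protodesilylation clears indole C2, both standard desilylations.

**Compound list**

1 | 4-bromo-1H-imidazole | Brc1c[nH]cn1 | starting material
2 | sodium 4-bromoimidazolide (not isolated) | [Na+].Brc1c[n-]cn1 | intermediate
3 | 4-bromo-1-{[2-(trimethylsilyl)ethoxy]methyl}-1H-imidazole | Brc1cn(COCC[Si](C)(C)C)cn1 | intermediate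
4 | 2-lithio-4-bromo-1-SEM-imidazole (not isolated) | [Li]c1nc(Br)cn1COCC[Si](C)(C)C | intermediate
5 | 4-bromo-2-iodo-1-{[2-(trimethylsilyl)ethoxy]methyl}-1H-imidazole | Ic1nc(Br)cn1COCC[Si](C)(C)C | intermediate
6 | triethylsilylacetylene | C#C[Si](CC)(CC)CC | starting material
7 | 4-bromo-1-SEM-2-[(triethylsilyl)ethynyl]-1H-imidazole | CC[Si](CC)(CC)C#Cc1nc(Br)cn1COCC[Si](C)(C)C | intermediate
8 | (1-tosyl-1H-indol-3-yl)boronic acid | Cc1ccc(cc1)S(=O)(=O)n1cc(B(O)O)c2ccccc12 | starting material
9 | 1-SEM-4-(1-tosyl-1H-indol-3-yl)-2-[(triethylsilyl)ethynyl]-1H-imidazole | CC[Si](CC)(CC)C#Cc1nc(cn1COCC[Si](C)(C)C)-c1cn(S(=O)(=O)c2ccc(C)cc2)c2ccccc12 | intermediate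
10 | 5-bromo-2-iodoaniline | Nc1cc(Br)ccc1I | starting material
11 | 6-bromo-3-[1-SEM-4-(1-tosyl-1H-indol-3-yl)-1H-imidazol-2-yl]-2-(triethylsilyl)-1H-indole | CC[Si](CC)(CC)c1[nH]c2cc(Br)ccc2c1-c1nc(cn1COCC[Si](C)(C)C)-c1cn(S(=O)(=O)c2ccc(C)cc2)c2ccccc12 | intermediate
12 | 6-bromo-3-[4-(1H-indol-3-yl)-1-SEM-1H-imidazol-2-yl]-2-(triethylsilyl)-1H-indole | CC[Si](CC)(CC)c1[nH]c2cc(Br)ccc2c1-c1nc(cn1COCC[Si](C)(C)C)-c1c[nH]c2ccccc12 | intermediate
13 | nortopsentin B | Brc1ccc2c(-c3nc(-c4c[nH]c5ccccc45)c[nH]3)c[nH]c2c1 | target

**Summary**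

Total steps: 7. Longest linear sequence: 7 steps (1 → 13); compounds 6, 8 and 10 enter as purchased partners.

**Steps most likely to fail**

1. Step 5 (heteroannulation). Palladium may also insert into the C–Br bond of 10 or of the product and give oligomers, the imidazole nitrogen may sequester the catalyst, or insertion may occur with the reverse orientation. The fallback gives up the annulation and attaches a preformed 6-bromoindole; it sets out from 3 and returns at 13.
   - Suzuki–Miyaura coupling of 3 with 8 should give 1-SEM-4-(1-tosylindol-3-yl)imidazole F1.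
   - C2 lithiation of F1 (n-BuLi, THF, −78 °C, short contact so that the SEM-assisted deprotonation between the nitrogens outruns lithiation next to the sulfonamide) and transmetalation with ZnCl2 should give the imidazol-2-ylzinc chloride F2.
   - Commercial 6-bromoindole is iodinated at C3 (I2, KOH, DMF) to 6-bromo-3-iodoindole F3 and N-tosylated (NaH, TsCl) to 6-bromo-3-iodo-1-tosylindole F4.
   - Negishi coupling of F2 with F4 (Pd(PPh3)4, THF, 50 °C) should react at the C–I bond only and give the bis-tosyl SEM-protected bisindolylimidazole F5.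
   - KOH as in step 6 should give the SEM-protected bisindolylimidazole F6, and TBAF as in step 7 should then give 13.

2. Step 4 (Suzuki coupling at imidazole C4). Protodeboronation of the indolylboronic acid may outrun a slow oxidative addition at the electron-rich C4–Br bond, and the aqueous base may hydrolyse the alkynyl–silicon bond. The fallback replaces boron by tin under base-free conditions; it sets out from 7 and returns at 9. 1-Tosyl-3-(tributylstannyl)indole F7 (from commercial 3-bromo-1-tosylindole, hexabutylditin, Pd(PPh3)4, toluene, 110 °C) is joined to 7 in a Stille coupling (Pd(PPh3)4, CuI, DMF, 90 °C), which should give 9 with no water or base present.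

3. Step 7 (double desilylation). Fluoride-induced cleavage of the C2–Si bond may stall on the deprotonated indole, and liberated formaldehyde may re-add to a ring nitrogen. The fallback uses Brønsted acid in place of attack at silicon; it sets out from 12 and returns at 13. TFA in CH2Cl2 at rt should remove the silyl group by ipso-protonation at indole C2 and open the SEM ether to the N-hydroxymethyl imidazole F8. Aqueous NH3 in MeOH should then release formaldehyde and give 13.

**Further compounds**

F1 | step 5 | 1-SEM-4-(1-tosyl-1H-indol-3-yl)-1H-imidazole | Cc1ccc(cc1)S(=O)(=O)n1cc(-c2cn(COCC[Si](C)(C)C)cn2)c2ccccc12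
F2 | step 5 | [1-SEM-4-(1-tosylindol-3-yl)imidazol-2-yl]zinc chloride | Cl[Zn]c1nc(cn1COCC[Si](C)(C)C)-c1cn(S(=O)(=O)c2ccc(C)cc2)c2ccccc12
F3 | step 5 | 6-bromo-3-iodo-1H-indole | Brc1ccc2c(I)c[nH]c2c1
F4 | step 5 | 6-bromo-3-iodo-1-tosyl-1H-indole | Cc1ccc(cc1)S(=O)(=O)n1cc(I)c2ccc(Br)cc12
F5 | step 5 | 6-bromo-1-tosyl-3-[1-SEM-4-(1-tosylindol-3-yl)imidazol-2-yl]-1H-indole | Cc1ccc(cc1)S(=O)(=O)n1cc(-c2nc(cn2COCC[Si](C)(C)C)-c2cn(S(=O)(=O)c3ccc(C)cc3)c3ccccc23)c2ccc(Br)cc12
F6 | step 5 | 6-bromo-3-[4-(1H-indol-3-yl)-1-SEM-imidazol-2-yl]-1H-indole | Brc1ccc2c(-c3nc(cn3COCC[Si](C)(C)C)-c3c[nH]c4ccccc34)c[nH]c2c1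
F7 | step 4 | 1-tosyl-3-(tributylstannyl)-1H-indole | CCCC[Sn](CCCC)(CCCC)c1cn(S(=O)(=O)c2ccc(C)cc2)c2ccccc12
F8 | step 7 | [2-(6-bromo-1H-indol-3-yl)-4-(1H-indol-3-yl)-1H-imidazol-1-yl]methanol | OCn1cc(-c2c[nH]c3ccccc23)nc1-c1c[nH]c2cc(Br)ccc12
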